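**Retrosynthetic overview**
- The target comes from one global H2/Pd reduction of an 18-membered macrocycle that still carries a C=O on the ring A benzylic carbon, an (E)-CH=CH between rings B and C, and a benzyl ether on ring C.
- The macrocycle is closed at the ring A–O–ring B ether by a biomimetic dehydrogenative phenol C–O coupling: the para-methoxyphenol of ring A is oxidised to its quinone monoketal, the ring B phenol adds, and methanol is lost. The ring A ketone steers the attack to the carbon between acyl and OMe.
- The seco ketone comes from Pd-catalysed α-arylation of 2'-hydroxy-5'-methoxyacetophenone with a ring D aryl bromide.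
- The aryl bromide comes from a Wittig reaction (ring B) on an aldehyde made by Ullmann coupling (ring C–O–ring D ether) of 4-(benzyloxy)-3-hydroxybenzaldehyde with 1-bromo-4-iodobenzene.
- Ring order: all four benzene rings are bought; the only ring formed is the macrocycle, in step 5.

Assumption: the target SMILES has no stereocentre and the 18-membered ring is conformationally mobile, so the compound is achiral and no enantiocontrol is needed.

Ring letters: A = methoxy/hydroxy ring; B = meta-phenylene bonded to A through O; C = phenol ring bonded to D through O; D = para-phenylene bonded to A through CH2CH2.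

**Step 1**
Reactants: 1 3-hydroxybenzyl alcohol
Product: 2 (3-hydroxybenzyl)triphenylphosphonium bromide
Conditions: PPh3·HBr (1.05 equiv), MeCN, reflux
Reagents that add atoms: triphenylphosphine hydrobromide, [PH+](c1ccccc1)(c1ccccc1)c1ccccc1.[Br-]
Why: The acid salt activates the benzylic alcohol for substitution by triphenylphosphine (phosphonium salt formation), and the phenol is inert under these acidic conditions.

**Step 2**
Reactants: 3 4-(benzyloxy)-3-hydroxybenzaldehyde; 4 1-bromo-4-iodobenzene
Product: 5 4-(benzyloxy)-3-(4-bromophenoxy)benzaldehyde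
Conditions: CuI (10 mol %), N,N-dimethylglycine·HCl (30 mol %), Cs2CO3 (2 equiv), 4 (1.5 equiv), 1,4-dioxane, 90 °C
Reagents that add atoms: none
Why: Ullmann diaryl ether synthesis in which the C–I bond of 4 reacts well before its C–Br bond and 3 has only one free phenol, so the ring C–O–ring D ether is placed meta to the formyl group and the bromide is kept for step 4.

**Step 3**
Reactants: 5 4-(benzyloxy)-3-(4-bromophenoxy)benzaldehyde; 2 (3-hydroxybenzyl)triphenylphosphonium bromide
Product: 7 3-[(E)-2-[4-(benzyloxy)-3-(4-bromophenoxy)phenyl]ethenyl]phenol, via Z-stilbene 6 (not isolated)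
Conditions: KOtBu (2.2 equiv), THF, 0 °C to rt; then I2 (5 mol %), CH2Cl2, daylight, rt
Reagents that add atoms: none
Why: Wittig olefination of the non-enolisable aldehyde with the semi-stabilised ylide (the second equivalent of base only forms the phenoxide), followed by iodine-catalysed Z-to-E equilibration so that one defined alkene is carried forward until it is hydrogenated in step 6.

**Step 4**
Reactants: 7 3-[(E)-2-[4-(benzyloxy)-3-(4-bromophenoxy)phenyl]ethenyl]phenol; 8 1-(2-hydroxy-5-methoxyphenyl)ethan-1-one (2'-hydroxy-5'-methoxyacetophenone)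
Product: 9 2-[4-[2-(benzyloxy)-5-[(E)-2-(3-hydroxyphenyl)ethenyl]phenoxy]phenyl]-1-(2-hydroxy-5-methoxyphenyl)ethan-1-one
Conditions: Pd2(dba)3 (2.5 mol %), XPhos (6 mol %), NaOtBu (4.5 equiv), 8 (1.2 equiv), THF, 65 °C; aq. NH4Cl
Reagents that add atoms: none
Why: Palladium-catalysed ketone α-arylation (Buchwald–Hartwig–Miura type) of the methyl ketone enolate, which with a bulky biarylphosphine outruns aryloxide C–O coupling and Heck reaction of the internal alkene, while the excess base holds both phenols as spectator aryloxides and the product as its enolate so that diarylation is suppressed.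

**Step 5**
Reactants: 9 2-[4-[2-(benzyloxy)-5-[(E)-2-(3-hydroxyphenyl)ethenyl]phenoxy]phenyl]-1-(2-hydroxy-5-methoxyphenyl)ethan-1-one
Product: 12 macrocyclic keto-stilbene benzyl ether (18-membered ring; the target skeleton with C=O at the ring A benzylic carbon, (E)-CH=CH between rings B and C and the ring C phenol as benzyl ether), via acyl quinone monoketal 10 (not isolated), via macrocyclic enol adduct 11 (not isolated)
Conditions: PhI(OAc)2 (1.05 equiv), MeOH, 0 °C; evaporate (toluene chase); Cs2CO3 (2 equiv), MeCN (1 mM), rt; filter; TsOH·H2O (1.5 equiv), rt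
Reagents that add atoms: methanol, CO (supplies one of the two ketal methoxy groups of 10 and 11, so statistically the methoxy group of 12)
Why: Proposed new method: PhI(OAc)2 in methanol dearomatises only the para-methoxyphenol of ring A to the acyl quinone monoketal 10 (the two-electron form of oxidative phenol coupling), whose C3 is the β-carbon of an alkylidene 1,3-dicarbonyl and so by far the most electrophilic site, so the ring B aryloxide adds there through an unstrained 18-membered transition state to give the stabilised 1,3-dicarbonyl enolate of 11 (racemic at C3), and acid-induced loss of methanol re-aromatises ring A with the aryloxy group between the acyl and methoxy groups; the closest known reactions are conjugate additions of thiols, amines and stabilised carbanions to quinone monoketals followed by aromatising loss of methanol, and the phenol-oxidation macroetherifications used for isodityrosine-type diaryl ethers.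

**Step 6**
Reactants: 12 macrocyclic keto-stilbene benzyl ether
Product: 13 CNP0179896.0 (target)
Conditions: H2 (4 atm), 10% Pd/C, AcOH–EtOAc (1:1), HClO4 (cat.), 50 °C
Reagents that add atoms: none
Why: Heterogeneous catalytic hydrogenation saturates the stilbene and cleaves the benzyl ether, and under acid the ortho-hydroxyaryl ketone is hydrogenolysed to the methylene through its benzylic alcohol, while the diaryl ethers and the arenes are inert.

**Compound list**
1 | 3-hydroxybenzyl alcohol | OCc1cccc(O)c1 | starting material
2 | (3-hydroxybenzyl)triphenylphosphonium bromide | Oc1cccc(C[P+](c2ccccc2)(c2ccccc2)c2ccccc2)c1.[Br-] | intermediate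
3 | 4-(benzyloxy)-3-hydroxybenzaldehyde | O=Cc1ccc(OCc2ccccc2)c(O)c1 | starting material
4 | 1-bromo-4-iodobenzene | Brc1ccc(I)cc1 | starting material
5 | 4-(benzyloxy)-3-(4-bromophenoxy)benzaldehyde | O=Cc1ccc(OCc2ccccc2)c(Oc2ccc(Br)cc2)c1 | intermediate
6 | 3-[(Z)-2-[4-(benzyloxy)-3-(4-bromophenoxy)phenyl]ethenyl]phenol | Oc1cccc(/C=C\c2ccc(OCc3ccccc3)c(Oc3ccc(Br)cc3)c2)c1 | intermediate
7 | 3-[(E)-2-[4-(benzyloxy)-3-(4-bromophenoxy)phenyl]ethenyl]phenol | Oc1cccc(/C=C/c2ccc(OCc3ccccc3)c(Oc3ccc(Br)cc3)c2)c1 | intermediate
8 | 1-(2-hydroxy-5-methoxyphenyl)ethan-1-one | CC(=O)c1cc(OC)ccc1O | starting material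
9 | 2-[4-[2-(benzyloxy)-5-[(E)-2-(3-hydroxyphenyl)ethenyl]phenoxy]phenyl]-1-(2-hydroxy-5-methoxyphenyl)ethan-1-one | COc1ccc(O)c(c1)C(=O)Cc1ccc(cc1)Oc1cc(/C=C/c2cccc(O)c2)ccc1OCc1ccccc1 | intermediate
10 | 2-[[4-[2-(benzyloxy)-5-[(E)-2-(3-hydroxyphenyl)ethenyl]phenoxy]phenyl]acetyl]-4,4-dimethoxycyclohexa-2,5-dien-1-one | COC1(OC)C=CC(=O)C(=C1)C(=O)Cc1ccc(cc1)Oc1cc(/C=C/c2cccc(O)c2)ccc1OCc1ccccc1 | intermediate
11 | macrocyclic oxa-Michael adduct of 10 (ring B oxygen bonded to C3 of the 4,4-dimethoxycyclohexenone; 1,3-dicarbonyl drawn as ring enol; racemic at C3; E alkene) | COC1(OC)C=CC(O)=C2C1Oc1cccc(c1)/C=C/c1ccc(OCc3ccccc3)c(c1)Oc1ccc(cc1)CC2=O | intermediate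
12 | macrocyclic keto-stilbene benzyl ether (18-membered; C=O on the ring A benzylic carbon, (E)-CH=CH between rings B and C, ring C O-benzyl) | COc1ccc(O)c2c1Oc1cccc(c1)/C=C/c1ccc(OCc3ccccc3)c(c1)Oc1ccc(cc1)CC2=O | intermediate
13 | CNP0179896.0 (18-membered bis(bibenzyl); ring A 4-methoxyphenol with CH2CH2 at C2 and the ring B aryloxy group at C3; ring C 4-hydroxy-3-aryloxyphenyl; achiral) | COc1ccc(O)c2c1Oc1cccc(c1)CCc1ccc(O)c(c1)Oc1ccc(cc1)CC2 | target

**Step count and risks**
Total steps: 6. Longest linear sequence: 5 (steps 2 to 6, from 3 and 4).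

Three steps most likely to fail:

1. Step 5 (oxidative macrocyclisation). The risks are competing oxidation of the free ring B phenol by PhI(OAc)2, oligomerisation, and C- instead of O-attack of the aryloxide. The fallback sets out from 9 and comes back at 11. Silylate only the unchelated ring B phenol of 9 (TBSCl, imidazole, DMF, 0 °C; the ring A phenol is hydrogen-bonded to the ketone and stays free) to give the ring B tert-butyldimethylsilyl ether of 9 F1. Oxidise it with PhI(OAc)2 in MeOH, where ring A is now the only phenol, to the silyl-protected acyl quinone monoketal F2. Release the aryloxide at high dilution with CsF in MeCN so that it adds as it forms and closes the ring to 11, which TsOH converts to 12 as in step 5.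

2. Step 4 (α-arylation with two unprotected phenols). The risk is that the chelated phenoxide of 8 makes enolate formation or transmetalation sluggish. The fallback sets out from 8 and comes back at 9. Mask the phenol of 8 (MOMCl, iPr2NEt, CH2Cl2) to give 1-[5-methoxy-2-(methoxymethoxy)phenyl]ethan-1-one F3. Arylate its simple mono-enolate with 7 (Pd2(dba)3, XPhos, NaOtBu, THF, 65 °C) to the methoxymethyl-protected deoxybenzoin F4. Remove the acetal with HCl in MeOH at 40 °C to reach 9.

3. Step 6 (triple reduction in one operation). The risk is that the hindered, chelated ketone stops at the alcohol stage or that the benzylic cation is trapped transannularly. The fallback sets out from 12 and comes back at 13. Hydrogenate under neutral conditions (H2 1 atm, 10% Pd/C, EtOAc, rt), which only saturates the alkene and removes the benzyl group, to give the macrocyclic keto-triphenol F5. Then deoxygenate the ketone by ionic hydrogenation (Et3SiH, TFA, CH2Cl2, rt), which gives 13.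

**Further compounds**
F1 | step 5 | ring B tert-butyldimethylsilyl ether of 9 | COc1ccc(O)c(c1)C(=O)Cc1ccc(cc1)Oc1cc(/C=C/c2cccc(O[Si](C)(C)C(C)(C)C)c2)ccc1OCc1ccccc1
F2 | step 5 | silyl-protected acyl quinone monoketal (ring B tert-butyldimethylsilyl ether of 10) | COC1(OC)C=CC(=O)C(=C1)C(=O)Cc1ccc(cc1)Oc1cc(/C=C/c2cccc(O[Si](C)(C)C(C)(C)C)c2)ccc1OCc1ccccc1
F3 | step 4 | 1-[5-methoxy-2-(methoxymethoxy)phenyl]ethan-1-one | CC(=O)c1cc(OC)ccc1OCOC
F4 | step 4 | methoxymethyl-protected deoxybenzoin (ring A O-methoxymethyl ether of 9) | COCOc1ccc(OC)cc1C(=O)Cc1ccc(cc1)Oc1cc(/C=C/c2cccc(O)c2)ccc1OCc1ccccc1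
F5 | step 6 | macrocyclic keto-triphenol (13 with C=O at the ring A benzylic carbon) | COc1ccc(O)c2c1Oc1cccc(c1)CCc1ccc(O)c(c1)Oc1ccc(cc1)CC2=O
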